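The route rests on cutting the C2–C3 bond of the pyranone ring. C2 is the CH(CH3) bound to O1 and C3 is the CH(CH3) next to the C4 ketone. A carbenoid at C3 can therefore insert into an O–CH2 hydrogen of an ethyl ether on the future O1. One chiral dirhodium-catalysed C–H insertion closes the heterocycle, makes its missing skeletal bond and sets the epimerisable cis-(2R,3S) pair under neutral conditions. The precursor is an aryl 1-diazoethyl ketone flanked by one ethoxy and one silyloxy group. Afterwards C6 is prenylated via its iodide. C8, the last free ring carbon, then adds to hexenal under iminium catalysis. No strongly basic step follows the ring closure.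

Key step: step 4

The enantiomer of the dirhodium prolinate is chosen to give (2R,3S)-7. The sense must be checked on the first run, and both antipodes of Rh2(DOSP)4 are equally available.

Numbering: O1, C2, C3, C4, C4a, C5–C8, C8a for all chromanones. The tricycles 16 and 17 use O1, C2, C3, C4, C4a, C5, C6, C6a, O7, C8, C9, C10, C10a, C10b.

Step 1
Reactants: 1 2,4,6-trihydroxypropiophenone
Product: 2 1-[2-hydroxy-4,6-bis(triisopropylsilyloxy)phenyl]propan-1-one
Conditions: iPr3SiCl (2.2 equiv), imidazole, DMF, 0 °C to rt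
Reagents that add atoms: triisopropylsilyl chloride, CC(C)[Si](Cl)(C(C)C)C(C)C
Why: Silyl ether formation caps the para phenol and one ortho phenol, and the last ortho phenol is hydrogen-bonded to the ketone and shielded, so the bulky chloride should stop at the bis-ether.

Step 2
Reactants: 2 1-[2-hydroxy-4,6-bis(triisopropylsilyloxy)phenyl]propan-1-one; 3 ethanol
Product: 4 1-[2-ethoxy-4,6-bis(triisopropylsilyloxy)phenyl]propan-1-one
Conditions: EtOH, PPh3, DIAD, THF, 0 °C to rt
Reagents that add atoms: ethanol (3), CCO
Why: Mitsunobu etherification alkylates the remaining chelated phenol under neutral conditions and so avoids the carbonate bases that strip or scramble aryl silyl ethers.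

Step 3
Reactants: 4 1-[2-ethoxy-4,6-bis(triisopropylsilyloxy)phenyl]propan-1-one
Product: 6 2-diazo-1-[2-ethoxy-4,6-bis(triisopropylsilyloxy)phenyl]propan-1-one, via trifluoroacetyl diketone 5 (not isolated)
Conditions: LiN(SiMe3)2, THF, −78 °C; CF3CO2CH2CF3, −78 °C; 5% aq HCl work-up; then 4-AcNHC6H4SO2N3, Et3N, H2O (1 equiv), MeCN, rt
Reagents that add atoms: 4-acetamidobenzenesulfonyl azide, CC(=O)Nc1ccc(cc1)S(=O)(=O)N=[N+]=[N-]; 2,2,2-trifluoroethyl trifluoroacetate, O=C(OCC(F)(F)F)C(F)(F)F (its CF3CO group stays only in 5)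
Why: In this Regitz-type detrifluoroacetylative diazo transfer, kinetic enolisation and Claisen acylation turn the ethyl ketone into a 1,3-diketone that takes N2 from the sulfonyl azide and sheds the trifluoroacetyl group, while −78 °C keeps the ortho silyl group from migrating to the enolate oxygen.

Step 4
Reactants: 6 2-diazo-1-[2-ethoxy-4,6-bis(triisopropylsilyloxy)phenyl]propan-1-one
Product: 7 (2R,3S)-2,3-dimethyl-5,7-bis(triisopropylsilyloxy)chroman-4-one
Conditions: Rh2(DOSP)4 (1 mol %, using the enantiomer that gives the (2R,3S) chromanone), hexane, 0 °C, slow addition of 6, argon; short pad of neutral silica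
Reagents that add atoms: none
Why: The divalent-rhodium dimer expels N2 from 6 and leaves an electrophilic keto-carbenoid at C3, which inserts into one C–H bond of the neighbouring OCH2 group through a concerted, hydride-transfer-like three-centre transition state made easy by the lone pair of O1. The closest known reaction type is the intramolecular C–H insertion of ortho-alkoxyaryl α-diazoketones under chiral dirhodium prolinates, which gives 2,3-disubstituted chroman-4-ones. The pyranone ring closes by 1,6-insertion through a chair-like six-membered array (C3, C4, C4a, C8a, O1, C2), and no five-membered carbocycle can compete because the atom in that position is O1 itself. C2 is set by the choice that the chiral carboxylate pocket makes between the two enantiotopic OCH2 hydrogens (insertion with retention), and C3 is set in the same event by the carbenoid face that bonds, the kinetic transition state placing both methyl groups cis. The step needs insertion to outrun oxonium-ylide formation, 1,2-hydride shift and carbene dimerisation, which is secured by the acyl-depleted lone pairs of O1, by the fact that only a primary CH3 could deliver the migrating hydride, by a second ortho oxygen that carries a bulky TIPS group without any O–C–H bond, and by slow addition in a cold hydrocarbon. The medium is neutral and the product is only passed through a short pad of neutral silica, so the kinetic cis pair should not epimerise.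

Step 5
Reactants: 7 (2R,3S)-2,3-dimethyl-5,7-bis(triisopropylsilyloxy)chroman-4-one
Product: 8 (2R,3S)-5,7-dihydroxy-2,3-dimethylchroman-4-one
Conditions: Et3N·3HF, THF, rt
Reagents that add atoms: none
Why: Fluoride-mediated desilylation in a mildly acidic buffer frees both phenols without enolising C3 or opening the ring by retro-oxa-Michael reaction, and the diol should allow enantiomeric enrichment by recrystallisation.

Step 6
Reactants: 8 (2R,3S)-5,7-dihydroxy-2,3-dimethylchroman-4-one
Product: 9 (2R,3S)-5-hydroxy-2,3-dimethyl-7-(triisopropylsilyloxy)chroman-4-one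
Conditions: iPr3SiCl (1.05 equiv), imidazole, CH2Cl2–DMF, 0 °C
Reagents that add atoms: triisopropylsilyl chloride, CC(C)[Si](Cl)(C(C)C)C(C)C
Why: This selective silylation works because the two free phenols differ far more than the two aryl silyl ethers of 7, the 7-OH being an acidic, unhindered vinylogous acid and the 5-OH being hydrogen-bonded to the C4 carbonyl, so one equivalent should cap O7 only.

Step 7
Reactants: 9 (2R,3S)-5-hydroxy-2,3-dimethyl-7-(triisopropylsilyloxy)chroman-4-one
Product: 10 (2R,3S)-5-hydroxy-6-iodo-2,3-dimethyl-7-(triisopropylsilyloxy)chroman-4-one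
Conditions: NIS (1.0 equiv), CH2Cl2, −20 to 0 °C, dark
Reagents that add atoms: N-iodosuccinimide, O=C1CCC(=O)N1I
Why: Electrophilic aromatic iodination should enter ortho to the free chelated phenol, as is usual for 2-hydroxy-4,6-dialkoxyaryl ketones and 5-hydroxy-7-alkoxyflavonoids, which marks C6 and leaves C8 open.

Step 8
Reactants: 10 (2R,3S)-5-hydroxy-6-iodo-2,3-dimethyl-7-(triisopropylsilyloxy)chroman-4-one; 11 tributyl(3-methylbut-2-en-1-yl)stannane
Product: 12 (2R,3S)-5-hydroxy-2,3-dimethyl-6-(3-methylbut-2-en-1-yl)-7-(triisopropylsilyloxy)chroman-4-one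
Conditions: 11 (1.5 equiv), Pd(PPh3)4 (10 mol %), DMF, 80 °C, degassed
Reagents that add atoms: tributyl(3-methylbut-2-en-1-yl)stannane (11), CCCC[Sn](CCCC)(CCCC)CC=C(C)C
Why: Stille cross-coupling delivers the prenyl group through its unsubstituted terminus without any base, so the C6–CH2 bond forms while C3 and the free phenol stay untouched.

Step 9
Reactants: 12 (2R,3S)-5-hydroxy-2,3-dimethyl-6-(3-methylbut-2-en-1-yl)-7-(triisopropylsilyloxy)chroman-4-one
Product: 13 (2R,3S)-5,7-dihydroxy-2,3-dimethyl-6-(3-methylbut-2-en-1-yl)chroman-4-one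
Conditions: Et3N·3HF, THF, rt
Reagents that add atoms: none
Why: Fluoride-mediated desilylation with the buffered HF source is too weakly acidic to cyclise the prenyl phenol and too weakly basic to epimerise C3.

Step 10
Reactants: 13 (2R,3S)-5,7-dihydroxy-2,3-dimethyl-6-(3-methylbut-2-en-1-yl)chroman-4-one; 14 (E)-hex-2-enal
Product: 16 lactol (2R,3S,10S)-5,8-dihydroxy-2,3-dimethyl-6-(3-methylbut-2-en-1-yl)-10-propyl-2,3,9,10-tetrahydro-4H,8H-pyrano[2,3-f]chromen-4-one as a mixture of anomers at the lactol carbon, via open-chain aldehyde 15 (not isolated)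
Conditions: 14 (1.5 equiv), (R)-2-[diphenyl(trimethylsilyloxy)methyl]pyrrolidine (20 mol %), PhCO2H (20 mol %), toluene, 0 °C to rt
Reagents that add atoms: (E)-hex-2-enal (14), CCC/C=C/C=O
Why: This is the iminium-catalysed Friedel–Crafts alkylation and hemiacetalisation known for electron-rich phenols and enals, in which C8 is the only free ring carbon and lies ortho or para to three oxygens, the CPh2(OSiMe3) group of the (R)-catalyst shields one face of the (E),s-trans iminium ion so that C8 attacks the Si face of the β-carbon to give the (S) centre, and the 7-OH traps the aldehyde as the lactol.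

Step 11
Reactants: 16 lactol (anomer mixture)
Product: 17 (2R,3S,10S)-5-hydroxy-2,3-dimethyl-6-(3-methylbut-2-en-1-yl)-10-propyl-2,3,9,10-tetrahydro-4H,8H-pyrano[2,3-f]chromene-4,8-dione
Conditions: Pr4N[RuO4] (5 mol %), N-methylmorpholine N-oxide (1.5 equiv), 4 Å MS, CH2Cl2, 0 °C to rt
Reagents that add atoms: none
Why: Ley–Griffith oxidation merges both lactol anomers into one lactone under nearly neutral conditions that should spare the trisubstituted alkene, the chelated phenol and all three stereocentres.

Step 12
Reactants: 17 lactone; 18 methanol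
Product: 19 methyl (3S)-3-[(2R,3S)-5,7-dihydroxy-2,3-dimethyl-6-(3-methylbut-2-en-1-yl)-4-oxochroman-8-yl]hexanoate
Conditions: MeOH, camphor-10-sulfonic acid (10 mol %), rt; solid NaHCO3 before concentration
Reagents that add atoms: methanol (18), CO
Why: Acid-catalysed lactone methanolysis (transesterification) opens the aryl ester, which has a good phenolic leaving group, in excess methanol, and the mild acid avoids base-induced C3 epimerisation and prenyl-phenol cyclisation while neutralisation before concentration prevents relactonisation.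

Compound list
1 | 2,4,6-trihydroxypropiophenone | CCC(=O)c1c(O)cc(O)cc1O | starting material
2 | 1-[2-hydroxy-4,6-bis(triisopropylsilyloxy)phenyl]propan-1-one | CCC(=O)c1c(O)cc(O[Si](C(C)C)(C(C)C)C(C)C)cc1O[Si](C(C)C)(C(C)C)C(C)C | intermediate
3 | ethanol | CCO | starting material
4 | 1-[2-ethoxy-4,6-bis(triisopropylsilyloxy)phenyl]propan-1-one | CCOc1cc(O[Si](C(C)C)(C(C)C)C(C)C)cc(O[Si](C(C)C)(C(C)C)C(C)C)c1C(=O)CC | intermediate
5 | 1-[2-ethoxy-4,6-bis(triisopropylsilyloxy)phenyl]-4,4,4-trifluoro-2-methylbutane-1,3-dione (not isolated) | CCOc1cc(O[Si](C(C)C)(C(C)C)C(C)C)cc(O[Si](C(C)C)(C(C)C)C(C)C)c1C(=O)C(C)C(=O)C(F)(F)F | intermediate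
6 | 2-diazo-1-[2-ethoxy-4,6-bis(triisopropylsilyloxy)phenyl]propan-1-one | CCOc1cc(O[Si](C(C)C)(C(C)C)C(C)C)cc(O[Si](C(C)C)(C(C)C)C(C)C)c1C(=O)C(C)=[N+]=[N-] | intermediate
7 | (2R,3S)-2,3-dimethyl-5,7-bis(triisopropylsilyloxy)chroman-4-one | CC(C)[Si](Oc1cc(O[Si](C(C)C)(C(C)C)C(C)C)c2c(c1)O[C@H](C)[C@H](C)C2=O)(C(C)C)C(C)C | intermediate
8 | (2R,3S)-5,7-dihydroxy-2,3-dimethylchroman-4-one | Oc1cc(O)c2c(c1)O[C@H](C)[C@H](C)C2=O | intermediate
9 | (2R,3S)-5-hydroxy-2,3-dimethyl-7-(triisopropylsilyloxy)chroman-4-one | CC(C)[Si](Oc1cc(O)c2c(c1)O[C@H](C)[C@H](C)C2=O)(C(C)C)C(C)C | intermediate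
10 | (2R,3S)-5-hydroxy-6-iodo-2,3-dimethyl-7-(triisopropylsilyloxy)chroman-4-one | c1c(O[Si](C(C)C)(C(C)C)C(C)C)c(I)c(O)c2c1O[C@H](C)[C@H](C)C2=O | intermediate
11 | tributyl(3-methylbut-2-en-1-yl)stannane | CCCC[Sn](CCCC)(CCCC)CC=C(C)C | starting material
12 | (2R,3S)-5-hydroxy-2,3-dimethyl-6-(3-methylbut-2-en-1-yl)-7-(triisopropylsilyloxy)chroman-4-one | c1c(O[Si](C(C)C)(C(C)C)C(C)C)c(CC=C(C)C)c(O)c2c1O[C@H](C)[C@H](C)C2=O | intermediate
13 | (2R,3S)-5,7-dihydroxy-2,3-dimethyl-6-(3-methylbut-2-en-1-yl)chroman-4-one | c1c(O)c(CC=C(C)C)c(O)c2c1O[C@H](C)[C@H](C)C2=O | intermediate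
14 | (E)-hex-2-enal | CCC/C=C/C=O | starting material
15 | (3S)-3-[(2R,3S)-5,7-dihydroxy-2,3-dimethyl-6-(3-methylbut-2-en-1-yl)-4-oxochroman-8-yl]hexanal (not isolated) | CCC[C@@H](CC=O)c1c(O)c(CC=C(C)C)c(O)c2c1O[C@H](C)[C@H](C)C2=O | intermediate
16 | (2R,3S,10S)-5,8-dihydroxy-2,3-dimethyl-6-(3-methylbut-2-en-1-yl)-10-propyl-2,3,9,10-tetrahydro-4H,8H-pyrano[2,3-f]chromen-4-one, both anomers | CCC[C@H]1CC(O)Oc2c(CC=C(C)C)c(O)c3c(c21)O[C@H](C)[C@H](C)C3=O | intermediate
17 | (2R,3S,10S)-5-hydroxy-2,3-dimethyl-6-(3-methylbut-2-en-1-yl)-10-propyl-2,3,9,10-tetrahydro-4H,8H-pyrano[2,3-f]chromene-4,8-dione | CCC[C@H]1CC(=O)Oc2c(CC=C(C)C)c(O)c3c(c21)O[C@H](C)[C@H](C)C3=O | intermediate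
18 | methanol | CO | starting material
19 | methyl (3S)-3-[(2R,3S)-5,7-dihydroxy-2,3-dimethyl-6-(3-methylbut-2-en-1-yl)-4-oxochroman-8-yl]hexanoate | CCC[C@@H](CC(=O)OC)c1c(O)c(CC=C(C)C)c(O)c2c1O[C@H](C)[C@H](C)C2=O | target

Total step count: 12. Longest linear sequence: 12 steps (1 to 19).

Steps most likely to fail

Step 4. The carbenoid may be diverted by hydride shift from its methyl group or by attack of O1 followed by ylide rearrangement. The catalyst may discriminate poorly between the enantiotopic hydrogens or between the cis and trans transition states. The kinetic cis pair may also epimerise on handling. The fallback sets out from 2, comes back at 7, and closes the ring at O1–C2 instead.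
- The dianion of 2 (LiN(iPr)2, THF, −78 °C) is added to acetaldehyde. This gives racemic 3-hydroxy-1-[2-hydroxy-4,6-bis(triisopropylsilyloxy)phenyl]-2-methylbutan-1-one F1 as a syn/anti mixture.
- The anti racemate is separated by chromatography and resolved by lipase-catalysed acetylation with vinyl acetate.
- The resolution should leave (2S,3S)-3-hydroxy-1-[2-hydroxy-4,6-bis(triisopropylsilyloxy)phenyl]-2-methylbutan-1-one F2 unreacted. It should convert the antipode into (2R,3R)-4-[2-hydroxy-4,6-bis(triisopropylsilyloxy)phenyl]-3-methyl-4-oxobutan-2-yl acetate F3.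
- Intramolecular Mitsunobu etherification of F2 (PPh3, DIAD, THF) lets the chelated phenol displace the activated carbinol with inversion. The anti aldol therefore becomes the cis chromanone 7.

Step 10. C-alkylation may be sluggish because the acyl group tempers the ring. 1,2-Addition followed by electrocyclisation may compete, and facial selectivity may be poor. The fallback sets out from 13, comes back at 17, and gives up catalyst control in favour of diastereomer separation.
- Knoevenagel condensation of butanal with Meldrum's acid gives 5-butylidene-2,2-dimethyl-1,3-dioxane-4,6-dione F4.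
- C8 of 13 adds to this strong acceptor (Yb(OTf)3 10 mol %, MeNO2, 50 °C). The 7-OH then opens the dioxanedione with loss of acetone and carbon dioxide, so the lactone forms directly and no lactol oxidation is needed.
- Because C2 and C3 are already fixed, 17 and its epimer (2R,3S,10R)-5-hydroxy-2,3-dimethyl-6-(3-methylbut-2-en-1-yl)-10-propyl-2,3,9,10-tetrahydro-4H,8H-pyrano[2,3-f]chromene-4,8-dione F5 are diastereomers and are separated by chromatography.

Step 7. Regiocontrol may be lost through attack at C8 or through double iodination. The fallback sets out from 9, comes back at 12, and bypasses steps 7 and 8 with a sigmatropic relay from O5, whose only free ortho position is C6.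
- Mitsunobu etherification of 9 with allyl alcohol (PPh3, DIAD, THF) gives (2R,3S)-5-(allyloxy)-2,3-dimethyl-7-(triisopropylsilyloxy)chroman-4-one F6.
- Thermal aromatic Claisen rearrangement in a neutral medium (1,2-dichlorobenzene, 180 °C) gives (2R,3S)-6-allyl-5-hydroxy-2,3-dimethyl-7-(triisopropylsilyloxy)chroman-4-one F7.
- Cross-metathesis with excess 2-methylbut-2-ene (second-generation Grubbs catalyst, CH2Cl2, 40 °C) turns the allyl group into the prenyl group of 12.

Further compounds
F1 | step 4 | 3-hydroxy-1-[2-hydroxy-4,6-bis(triisopropylsilyloxy)phenyl]-2-methylbutan-1-one, racemic syn/anti mixture | CC(O)C(C)C(=O)c1c(O)cc(O[Si](C(C)C)(C(C)C)C(C)C)cc1O[Si](C(C)C)(C(C)C)C(C)C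
F2 | step 4 | (2S,3S)-3-hydroxy-1-[2-hydroxy-4,6-bis(triisopropylsilyloxy)phenyl]-2-methylbutan-1-one | C[C@H](O)[C@H](C)C(=O)c1c(O)cc(O[Si](C(C)C)(C(C)C)C(C)C)cc1O[Si](C(C)C)(C(C)C)C(C)C
F3 | step 4 | (2R,3R)-4-[2-hydroxy-4,6-bis(triisopropylsilyloxy)phenyl]-3-methyl-4-oxobutan-2-yl acetate | C[C@@H](OC(C)=O)[C@@H](C)C(=O)c1c(O)cc(O[Si](C(C)C)(C(C)C)C(C)C)cc1O[Si](C(C)C)(C(C)C)C(C)C
F4 | step 10 | 5-butylidene-2,2-dimethyl-1,3-dioxane-4,6-dione | CCCC=C1C(=O)OC(C)(C)OC1=O
F5 | step 10 | (2R,3S,10R)-5-hydroxy-2,3-dimethyl-6-(3-methylbut-2-en-1-yl)-10-propyl-2,3,9,10-tetrahydro-4H,8H-pyrano[2,3-f]chromene-4,8-dione | CCC[C@@H]1CC(=O)Oc2c(CC=C(C)C)c(O)c3c(c21)O[C@H](C)[C@H](C)C3=O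
F6 | step 7 | (2R,3S)-5-(allyloxy)-2,3-dimethyl-7-(triisopropylsilyloxy)chroman-4-one | c1c(O[Si](C(C)C)(C(C)C)C(C)C)cc(OCC=C)c2c1O[C@H](C)[C@H](C)C2=O
F7 | step 7 | (2R,3S)-6-allyl-5-hydroxy-2,3-dimethyl-7-(triisopropylsilyloxy)chroman-4-one | c1c(O[Si](C(C)C)(C(C)C)C(C)C)c(CC=C)c(O)c2c1O[C@H](C)[C@H](C)C2=O
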